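**Plan**
- Retrosynthetic cuts, in order: the two aryl O–Si bonds; the C3–OH bond (oxidation of a flavanone enol silane); C2–C3 of ring C (carbenoid C–H insertion of a diazomethyl ketone); the three aryl–prenyl bonds at C6, C8 and C3' in one operation; O1–C2 (aryl benzyl ether).
- Forward: rings A and B are bought as phenols and iodinated where needed. They are joined through O1–C2 and prenylated three times at once. The acetyl group is then turned into the diazoketone, and ring C, the only ring that is made, is closed last by C2–C3.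
- Enabling feature: C2 is a CH2 bonded to O1 and benzylic to ring B, whose C4' oxygen stands para to it, so its C–H bonds are the most hydridic in the molecule. They lie 1,6 to C3, and the 1,5 position is O1, which carries no hydrogen. The C8 prenyl group and C4a, both ortho to O1, turn the O1–C2 bond out of the ring A plane and toward C3.
- Stereochemistry: C2 comes from the chiral dirhodium carboxylate, which chooses between the two enantiotopic C2 hydrogens. C3 comes from C2, because the oxidant adds to the C3=C4 enol silane anti to the 2-aryl group, which gives the 2,3-trans (2R,3R) series.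

Key step: step 8

Assumption: the sense of induction of the dirhodium catalyst on this diazoketone cannot be told in advance. Whichever catalyst enantiomer delivers the (2S)-flavanone is taken.
Abbreviations: TBS = tert-butyldimethylsilyl, TMS = trimethylsilyl, prenyl = 3-methylbut-2-en-1-yl, MOM = methoxymethyl.

Step 1
Reactants: 1 1-(2,4-dihydroxyphenyl)ethanone
Product: 2 1-(2,4-dihydroxy-3,5-diiodophenyl)ethanone
Conditions: N-iodosuccinimide (2.1 equiv), MeCN, 0 °C to rt
Reagents that add atoms: N-iodosuccinimide O=C1CCC(=O)N1I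
Why: Twofold electrophilic aromatic iodination goes to C3 and C5 of the ketone, the only positions ortho or para to both hydroxyl groups, while C6 is meta to both and stays untouched.

Step 2
Reactants: 2 1-(2,4-dihydroxy-3,5-diiodophenyl)ethanone
Product: 3 1-[4-(TBS-oxy)-2-hydroxy-3,5-diiodophenyl]ethanone
Conditions: TBSCl (1.05 equiv), imidazole, DMF, 0 °C to rt
Reagents that add atoms: tert-butyldimethylsilyl chloride CC(C)(C)[Si](C)(C)Cl
Why: Chemoselective O-silylation, because the 2-OH is tied up in a hydrogen bond to the acetyl oxygen, so one equivalent of TBSCl should silylate the free and more acidic 4-OH.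

Step 3
Reactants: 4 4-hydroxy-3-iodobenzaldehyde
Product: 5 4-(TBS-oxy)-3-iodobenzaldehyde
Conditions: TBSCl, imidazole, CH2Cl2, rt
Reagents that add atoms: tert-butyldimethylsilyl chloride CC(C)(C)[Si](C)(C)Cl
Why: Standard O-silylation of a phenol masks the future 4'-OH as a donor group that survives the neutral or weakly basic steps that follow.

Step 4
Reactants: 5 4-(TBS-oxy)-3-iodobenzaldehyde
Product: 6 [4-(TBS-oxy)-3-iodophenyl]methanol
Conditions: NaBH4, MeOH/THF, 0 °C
Reagents that add atoms: none
Why: Hydride reduction of the aldehyde with NaBH4 leaves the aryl iodide and the aryl silyl ether untouched.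

Step 5
Reactants: 3 1-[4-(TBS-oxy)-2-hydroxy-3,5-diiodophenyl]ethanone, 6 [4-(TBS-oxy)-3-iodophenyl]methanol
Product: 7 1-{4-(TBS-oxy)-2-[4-(TBS-oxy)-3-iodobenzyloxy]-3,5-diiodophenyl}ethanone
Conditions: PPh3, diisopropyl azodicarboxylate (DIAD), THF (concentrated), 0 °C to rt
Reagents that add atoms: none
Why: Mitsunobu etherification joins the acidic, iodine-flanked phenol 3 and the primary benzylic alcohol 6 under neutral conditions that spare both aryl silyl ethers, and it makes the O1–C2 bond.

Step 6
Reactants: 7 1-{4-(TBS-oxy)-2-[4-(TBS-oxy)-3-iodobenzyloxy]-3,5-diiodophenyl}ethanone, 8 tributyl(3-methylbut-2-en-1-yl)stannane (3.6 equiv)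
Product: 9 1-{4-(TBS-oxy)-2-[4-(TBS-oxy)-3-prenylbenzyloxy]-3,5-diprenylphenyl}ethanone
Conditions: Pd(PPh3)4 (10 mol %), DMF, 90 °C
Reagents that add atoms: none
Why: Threefold Migita–Kosugi–Stille coupling, in which the aryl iodides add readily to zerovalent palladium and the prenylstannane transfers its allyl unit mainly at the tin-bearing carbon, should set all three linear prenyl groups under neutral conditions that spare ketone, benzyl ether and silyl ethers.

Step 7
Reactants: 9 1-{4-(TBS-oxy)-2-[4-(TBS-oxy)-3-prenylbenzyloxy]-3,5-diprenylphenyl}ethanone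
Product: 11 2-diazo-1-{4-(TBS-oxy)-2-[4-(TBS-oxy)-3-prenylbenzyloxy]-3,5-diprenylphenyl}ethanone, via trifluoroacetyl diketone 10 (not isolated)
Conditions: LiN(SiMe3)2, THF, −78 °C; CF3CO2CH2CF3; dilute HCl work-up; then MeSO2N3, Et3N, H2O (1 equiv), MeCN, rt
Reagents that add atoms: 2,2,2-trifluoroethyl trifluoroacetate O=C(OCC(F)(F)F)C(F)(F)F; methanesulfonyl azide CS(=O)(=O)N=[N+]=[N-]
Why: In this detrifluoroacetylative Regitz diazo transfer the kinetic lithium enolate is C-acylated to the activated 1,3-diketone 10, which takes the diazo group from the sulfonyl azide and loses the trifluoroacetyl group, a standard way from aryl methyl ketones to diazomethyl ketones.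

Step 8
Reactants: 11 2-diazo-1-{4-(TBS-oxy)-2-[4-(TBS-oxy)-3-prenylbenzyloxy]-3,5-diprenylphenyl}ethanone
Product: 12 (2S)-7-(TBS-oxy)-2-[4-(TBS-oxy)-3-prenylphenyl]-6,8-diprenylchroman-4-one
Conditions: Rh2(PTTL)4 (dirhodium tetrakis[N-phthaloyl-tert-leucinate], 1 mol %) of the appropriate hand for (2S)-12, 4 Å molecular sieves, toluene, −10 °C, 11 added over 3 h
Reagents that add atoms: none
Why: Loss of N2 from 11 at an axial site of the dirhodium core gives an electrophilic rhodium carbenoid at C3, which inserts into a C2–H bond through a three-centre, hydride-transfer-like transition state in which the positive charge building at C2 is carried by O1 and by the para silyloxy group of ring B. The closest known reaction type is the dirhodium-carboxylate-catalysed intramolecular C–H insertion of 2-alkoxyaryl diazoketones to 2-substituted chroman-4-ones, backed by asymmetric carbenoid insertion next to the oxygen of 4-alkoxybenzyl ethers used as an aldol surrogate. Ring C (O1–C2–C3–C4–C4a–C8a) closes in the 1,6-insertion mode, because the usually faster 1,5 mode is not open: the atom in that position is O1, which bears no hydrogen. The only new stereocentre, C2, is controlled by the chiral carboxylate ligands, whose phthalimido walls leave one of the two enantiotopic C2 hydrogens accessible, and (2S)-12 has the spatial arrangement of C2 in the target (the descriptor changes to R once C3 carries oxygen). The step needs C–H insertion to win over attack of O1 on the carbenoid (oxonium ylide, then 1,2-shift of the benzyl group), over cyclopropanation of the prenyl groups and over carbene dimerisation. The substrate helps because the para silyloxy group makes the C2–H bonds unusually hydridic, because the C8 prenyl group and C4a crowd the lone pairs of O1 while pushing the C2–H bonds toward C3, because both ring A prenyl groups are meta to C4a and cannot reach C3 while the ring B prenyl group could do so only through a ring of eleven atoms, and because slow addition keeps 11 dilute.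

Step 9
Reactants: 12 (2S)-7-(TBS-oxy)-2-[4-(TBS-oxy)-3-prenylphenyl]-6,8-diprenylchroman-4-one
Product: 15 (2R,3R)-7-(TBS-oxy)-2-[4-(TBS-oxy)-3-prenylphenyl]-3-hydroxy-6,8-diprenylchroman-4-one, via trimethylsilyl enol ether 13 (not isolated), via silyloxy epoxide 14 (not isolated)
Conditions: TMSOTf, Et3N, CH2Cl2, 0 °C; NaHCO3/pentane work-up; dimethyldioxirane (1.0 equiv, acetone), CH2Cl2, −78 °C; then 10 % aq citric acid, THF, 0 °C
Reagents that add atoms: trimethylsilyl trifluoromethanesulfonate C[Si](C)(C)OS(=O)(=O)C(F)(F)F; dimethyldioxirane CC1(C)OO1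
Why: In this Rubottom oxidation soft enolisation avoids a free enolate that could open ring C at O1–C2, the aryl-conjugated enol silane 13 should take up one equivalent of the dioxirane far faster than the three trisubstituted prenyl double bonds, and the oxidant adds anti to the 2-aryl group, so that hydrolysis of 14 sets C3 as R, trans to C2.

Step 10
Reactants: 15 (2R,3R)-7-(TBS-oxy)-2-[4-(TBS-oxy)-3-prenylphenyl]-3-hydroxy-6,8-diprenylchroman-4-one
Product: 16 Lespeflorin B3, (2R,3R)-3,7-dihydroxy-2-(4-hydroxy-3-prenylphenyl)-6,8-diprenylchroman-4-one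
Conditions: Bu4NF (2.2 equiv), AcOH (2.5 equiv), THF, 0 °C
Reagents that add atoms: none
Why: Fluoride-induced cleavage of the two aryl silyl ethers, buffered with AcOH, should free both phenols without epimerising C3 or opening ring C, and it never exposes the ortho-prenylphenols to strong acid.

**Compound list**
1 | 1-(2,4-dihydroxyphenyl)ethanone | CC(=O)c1ccc(O)cc1O | starting material
2 | 1-(2,4-dihydroxy-3,5-diiodophenyl)ethanone | CC(=O)c1cc(I)c(O)c(I)c1O | intermediate
3 | 1-[4-(TBS-oxy)-2-hydroxy-3,5-diiodophenyl]ethanone | CC(=O)c1cc(I)c(O[Si](C)(C)C(C)(C)C)c(I)c1O | intermediate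
4 | 4-hydroxy-3-iodobenzaldehyde | O=Cc1ccc(O)c(I)c1 | starting material
5 | 4-(TBS-oxy)-3-iodobenzaldehyde | O=Cc1ccc(O[Si](C)(C)C(C)(C)C)c(I)c1 | intermediate
6 | [4-(TBS-oxy)-3-iodophenyl]methanol | OCc1ccc(O[Si](C)(C)C(C)(C)C)c(I)c1 | intermediate
7 | triiodo aryl benzyl ether ketone | CC(=O)c1cc(I)c(O[Si](C)(C)C(C)(C)C)c(I)c1OCc2ccc(O[Si](C)(C)C(C)(C)C)c(I)c2 | intermediate
8 | tributyl(3-methylbut-2-en-1-yl)stannane | CCCC[Sn](CCCC)(CCCC)CC=C(C)C | starting material
9 | triprenyl aryl benzyl ether ketone | CC(=O)c1cc(CC=C(C)C)c(O[Si](C)(C)C(C)(C)C)c(CC=C(C)C)c1OCc2ccc(O[Si](C)(C)C(C)(C)C)c(CC=C(C)C)c2 | intermediate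
10 | 4,4,4-trifluoro-1-aryl-butane-1,3-dione from 9 | O=C(CC(=O)C(F)(F)F)c1cc(CC=C(C)C)c(O[Si](C)(C)C(C)(C)C)c(CC=C(C)C)c1OCc2ccc(O[Si](C)(C)C(C)(C)C)c(CC=C(C)C)c2 | intermediate
11 | diazomethyl ketone | [N-]=[N+]=CC(=O)c1cc(CC=C(C)C)c(O[Si](C)(C)C(C)(C)C)c(CC=C(C)C)c1OCc2ccc(O[Si](C)(C)C(C)(C)C)c(CC=C(C)C)c2 | intermediate
12 | (2S)-flavanone, bis-TBS ether | CC(C)=CCc1cc([C@H]2Oc3c(cc(CC=C(C)C)c(O[Si](C)(C)C(C)(C)C)c3CC=C(C)C)C(=O)C2)ccc1O[Si](C)(C)C(C)(C)C | intermediate
13 | (2S)-4-(TMS-oxy)-2H-chromene (enol silane of 12) | CC(C)=CCc1cc([C@H]2Oc3c(cc(CC=C(C)C)c(O[Si](C)(C)C(C)(C)C)c3CC=C(C)C)C(O[Si](C)(C)C)=C2)ccc1O[Si](C)(C)C(C)(C)C | intermediate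
14 | 3,4-epoxide of 13, oxygen on the face anti to the 2-aryl group | CC(C)=CCc1cc([C@H]2Oc3c(cc(CC=C(C)C)c(O[Si](C)(C)C(C)(C)C)c3CC=C(C)C)[C@]4(O[Si](C)(C)C)O[C@H]24)ccc1O[Si](C)(C)C(C)(C)C | intermediate
15 | (2R,3R)-dihydroflavonol, 7,4'-bis-TBS ether | CC(C)=CCc1cc([C@H]2Oc3c(cc(CC=C(C)C)c(O[Si](C)(C)C(C)(C)C)c3CC=C(C)C)C(=O)[C@@H]2O)ccc1O[Si](C)(C)C(C)(C)C | intermediate
16 | Lespeflorin B3 | CC(C)=CCc1cc([C@H]2Oc3c(cc(CC=C(C)C)c(O)c3CC=C(C)C)C(=O)[C@@H]2O)ccc1O | target

**Step count:** 10 steps in total. The longest linear sequence is 8 steps (1, 2, 5–10, or equally 3–10).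

**Steps most likely to fail**

1. Step 8.
   - What may go wrong: O1 may attack the carbenoid, and the oxonium ylide may then shift the electron-rich benzyl group from oxygen to carbon. The catalyst may also discriminate poorly between the two enantiotopic C2 hydrogens.
   - Fallback: it gives up the carbenoid and builds the same stereodiad from a chalcone. It sets out from 2 and 4 and comes back at 16.
   - Both are protected with MOMCl (NaH, DMF for 2; iPr2NEt, CH2Cl2 for 4) to the bis-MOM ketone F1 and the MOM aldehyde F2.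
   - Claisen–Schmidt condensation (KOH, EtOH) gives the triiodochalcone F3, and threefold Stille coupling with 8 (Pd(PPh3)4, DMF) gives the triprenylchalcone F4.
   - Juliá–Colonna epoxidation (poly-L-leucine, urea–H2O2, DBU, THF) is a nucleophilic epoxidation that touches only the enone, and it gives the (αR,βS)-epoxychalcone F5.
   - HCl in MeOH (45 °C) removes the three MOM groups. The freed phenol then opens the epoxide at the benzylic carbon with inversion to give 16.

2. Step 9.
   - What may go wrong: oxygen transfer to the prenyl double bonds may compete with oxidation of the enol silane. Transient opening of ring C at O1–C2 during enolisation would also erode the configuration at C2.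
   - Fallback: it replaces the epoxidising oxidant by an electrophile that does not react with isolated alkenes. It sets out from 13 and comes back at 15.
   - O-selective nitroso aldol reaction with nitrosobenzene (Et3SiOTf 5 mol %, CH2Cl2, −78 °C), again anti to the 2-aryl group, gives the 3-anilinooxy flavanone F6.
   - N–O cleavage with CuSO4 (30 mol %) in MeOH at 0 °C then gives 15.

3. Step 6.
   - What may go wrong: allyl transposition during transmetalation may put branched 1,1-dimethylallyl groups on the rings. Conversion of the doubly ortho-substituted C8 iodide may be incomplete, and protodeiodination may occur.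
   - Fallback: it separates C–C coupling from olefin substitution. It sets out from 7 and comes back at 9.
   - Threefold Stille coupling with allyltributylstannane (Pd(PPh3)4, DMF, 80 °C), in which transposition has no consequence, gives the triallyl ketone F7.
   - Threefold cross-metathesis in 2-methylbut-2-ene/CH2Cl2 with the second-generation Grubbs catalyst RuCl2(H2IMes)(PCy3)(=CHPh) at 40 °C then gives 9.

**Further compounds**
F1 | step 8 | 1-[3,5-diiodo-2,4-bis(methoxymethoxy)phenyl]ethanone | CC(=O)c1cc(I)c(OCOC)c(I)c1OCOC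
F2 | step 8 | 3-iodo-4-(methoxymethoxy)benzaldehyde | O=Cc1ccc(OCOC)c(I)c1
F3 | step 8 | (E)-1-[3,5-diiodo-2,4-bis(methoxymethoxy)phenyl]-3-[3-iodo-4-(methoxymethoxy)phenyl]prop-2-en-1-one | O=C(/C=C/c1ccc(OCOC)c(I)c1)c2cc(I)c(OCOC)c(I)c2OCOC
F4 | step 8 | (E)-1-[2,4-bis(methoxymethoxy)-3,5-diprenylphenyl]-3-[4-(methoxymethoxy)-3-prenylphenyl]prop-2-en-1-one | O=C(/C=C/c1ccc(OCOC)c(CC=C(C)C)c1)c2cc(CC=C(C)C)c(OCOC)c(CC=C(C)C)c2OCOC
F5 | step 8 | (αR,βS)-trans-epoxide of F4 | O=C([C@@H]1O[C@H]1c2ccc(OCOC)c(CC=C(C)C)c2)c3cc(CC=C(C)C)c(OCOC)c(CC=C(C)C)c3OCOC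
F6 | step 9 | (2R,3R)-3-(anilinooxy)-7-(TBS-oxy)-2-[4-(TBS-oxy)-3-prenylphenyl]-6,8-diprenylchroman-4-one | CC(C)=CCc1cc([C@H]2Oc3c(cc(CC=C(C)C)c(O[Si](C)(C)C(C)(C)C)c3CC=C(C)C)C(=O)[C@@H]2ONc4ccccc4)ccc1O[Si](C)(C)C(C)(C)C
F7 | step 6 | 1-{3,5-diallyl-2-[3-allyl-4-(TBS-oxy)benzyloxy]-4-(TBS-oxy)phenyl}ethanone | CC(=O)c1cc(CC=C)c(O[Si](C)(C)C(C)(C)C)c(CC=C)c1OCc2ccc(O[Si](C)(C)C(C)(C)C)c(CC=C)c2
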